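**Remark on conventions:** ring atoms keep the target's numbering throughout (C1 = tertiary carbinol carrying C7, C2 = the carbon that ends as CH–OBz, C3=C4 = alkene, C5 and C6 = secondary carbinols, C6 next to C1). "Upper face" means the face of the C1 hydroxyl. The C1 descriptor switches between R and S along the route only because substituent priorities change; the centre is never touched after step 1.

**Compounds:** 1 benzoic acid; 2 dioxygen; 3 cis-diol acid; 4 diol methyl ester; 5 C2 silyl ether; 6 vinyl epoxide; 7 triol silyl ether; 8 tetraol ester; 9 bis-ketal cis-diol; 10 enone; 11 bis-ketal trans-diol; 12 triol; 13 benzoyl chloride; 14 protected dibenzoate; 15 target.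

## Analysis of the target

Target 15 is a cyclohexene (C1–C6, alkene C3=C4) in which every sp3 ring carbon carries oxygen, with one exocyclic carbon, C7, as a benzoyloxymethyl group on C1. It has four stereocentres: C1 (S, fully substituted), C2 (S), C5 (R) and C6 (S). The C1 and C6 hydroxyls lie on one face and the C2 benzoate and C5 hydroxyl on the other, so C1/C2 and C5/C6 are trans and C1/C6 is cis. Five oxygens must end up differentiated: benzoates on the primary C7 oxygen and the allylic C2 oxygen, free hydroxyls at tertiary C1 and at C5 and C6. The benzoates sit next to free hydroxyls and migrate under base, the allylic C2 ester and C5 alcohol can ionize under strong acid, and the diene intermediates aromatize on dehydration. The difficulty is the tetrasubstituted C1 carbinol of defined absolute configuration and the placing of three further oxygens relative to it without heavy protecting-group traffic. The strategy rests on the unit C7–C1(O)–C2(O) inside the six-membered ring: it is benzoic acid (1) oxidized at its ipso and ortho carbons, with C3–C6 as the diene left after dearomatization. The enzymatic diol is cis, and matching it to the cis C1/C6 pair would lead into the mirror-image series. For this enantiomer the ortho carbinol is therefore C2 and has to be inverted, and the C5/C6 diol has to be built on the diene.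

## Retrosynthetic reasoning

**15 ⇒ 14.** The last bonds cut are the two acetal C–O bonds at the C5 and C6 oxygens. The benzoates of 15 would migrate under base, so the final unmasking must be acidic and must release only the C5/C6 diol. A bis-ketal on exactly this trans-diol (14) meets that.

**14 ⇒ 12 + 13.** Both ester C–O bonds (at the C7 and C2 oxygens) are cut together, giving triol 12 and two equivalents of benzoyl chloride 13. The forward acylation has to tell a primary and a secondary hydroxyl from the tertiary one at C1. Steric differentiation should suffice, so the C1 hydroxyl needs no protecting group at any stage.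

**12 ⇒ 11.** C7 is taken back to the ester oxidation level. The ester is kept this long because the key step delivers it, because it tempers the diene in the early intermediates, and because a free primary hydroxyl at C7 would compete earlier as a directing and acylation site.

**11 ⇒ 10 ⇒ 9.** The C2–H bond is cut: the trans C1/C2 diol 11 comes from ketone 10, and 10 from the cis-diol 9. This inversion is the price of using the enzymatic diol in the correct absolute series. The forward reduction must bring hydride to the upper face, against the intrinsic axial-attack preference, and only intramolecular delivery from the C1 hydroxyl can enforce that. The oxidation needs C2–OH to be the only oxidizable hydroxyl, hence the C5/C6 mask.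

**9 ⇒ 7 (through 8).** The bis-ketal is removed and the C2 hydroxyl re-silylated. Forward, one acidic operation should exchange the protecting groups: silyl off C2 (giving 8), ketal onto the only trans-diequatorial secondary diol.

**7 ⇒ 6.** The C5–O bond is cut, not C6–O. The trans C5/C6 diol arises by anti addition of an oxygen nucleophile at the allylic carbon C5 of vinyl epoxide 6. C5 is the activated terminus, and attack there leaves the C6–O bond, already on the upper face, unchanged.

**6 ⇒ 5.** The epoxide C–O bonds at C5 and C6 are cut. The oxygen must go to the C5=C6 half of a conjugated diene and to the upper face. The free tertiary hydroxyl at C1 is allylic to exactly that alkene and on that face, so hydroxyl-directed oxygen transfer is the matching reaction. The C2 oxygen must not direct and should screen C3=C4, hence silyl ether 5.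

**5 ⇒ 4 ⇒ 3.** The O–Si bond and the ester O–CH3 bond are cut. These are two protecting operations that also make the acid-labile diol acid 3 easier to handle.

**3 ⇒ 1 + 2.** C1–O and C2–O are cut together, which restores the aromatic ring of 1. No chemical reagent is known to add dioxygen 2 across the ipso and ortho carbons of an arene enantioselectively; a dioxygenase does so and fixes C1 in the sense that 15 requires.

## Alternatives that were turned down

**Alternative 1:** The ring is cut at C1–C2 and C5–C6. (1E,3E)-1,4-Diacetoxybutadiene A1 supplies C2–C5 with both allylic oxygens, and methyl 2-oxo-1,3-dioxole-4-carboxylate A2 supplies C7, C1 and C6 with their oxygens tied as a carbonate. A chiral oxazaborolidinium Lewis acid would promote the Diels–Alder reaction through an ester-endo transition state to cycloadduct A3.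
- For: all six ring carbons, C7, all four stereocentres and all ring oxygens arrive in one catalytic asymmetric step from achiral materials, with the C2 oxygen already trans to the C1 oxygen. On convergence and on stereocentres per step it is stronger than the chosen route, and it needs no fermentation.
- Against: A2 is a trisubstituted alkene with two oxygen donors and is a weak dienophile. A1 is hindered at both termini. A2 offers the Lewis acid two carbonyls, so facial and endo/exo control are uncertain. In A3 the C2 and C5 oxygens are near-equivalent allylic acetates that must end as benzoate and free hydroxyl. The ester cannot be reduced selectively beside acetates and a carbonate. The endgame therefore becomes an oxygen-differentiation problem.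
- Comparison: the chosen route introduces each oxygen singly and already distinguished, at the cost of one inversion at C2.

**Alternative 2:** The ring is cut at C1–C6 and C4–C5. 3-Hydroxy-2-pyrone A4 supplies C7 and C1–C4, and (E)-hex-3-ene-2,5-dione A5 supplies C5 and C6. An amine base would catalyse the [4+2] cycloaddition to the lactone-bridged bicycle A6.
- For: the C1 carbinol with C7 at the acid level is formed in the C–C bond-forming step, the trans-diacetyl unit fixes the C5/C6 relationship, and the reagents are commodity chemicals. Independence from a biotransformation is a point on which it is stronger.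
- Against: C5 and C6 carry carbon substituents, so two Baeyer–Villiger oxidations are needed beside an alkene. The bridging oxygen sits on C4, whereas 15 needs oxygen on C2 and the alkene at C3=C4, so a stereocontrolled 1,3-transposition of that oxygen is also required. Enantio- and endo/exo control must both hold.
- Comparison: the chosen route makes no C–C bond and moves no oxygen, since the enzyme places C1–O and C2–O on the correct carbons. It should be clearly shorter in redox operations.

**Alternative 3:** The C5–O and C6–O bonds are cut in an epoxide on the symmetric p-quinol A8, which anodic oxidation of 4-hydroxybenzyl benzoate A7 would provide. A chiral primary-amine salt with aqueous peroxide would epoxidize one enantiotopic enone syn to the tertiary hydroxyl, giving A9.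
- For: C7 is at its final oxidation level and already benzoylated, the C1 carbinol and the upper-face C5/C6 oxygens arrive within two steps from an achiral phenol, and the sequence is catalytic and scalable. On step count to the first chiral intermediate it is stronger than the chosen route.
- Against: the carbonyl of A9 is at C4, while 15 needs oxygen at C2 (trans to C1–OH) and the alkene at C3=C4, so a stereocontrolled 1,3-oxygen transposition is needed. Until that is done the epoxide is an epoxy ketone, whose opening favours C6 rather than C5, which would invert the wrong carbon. The quinol benzoate is base-sensitive, and the enantioselectivity of the desymmetrization is unproven for this substrate.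
- Comparison: the chosen route has the C2 oxygen on the right carbon from the key step and only has to invert its configuration, and its epoxide is opened at a carbon that is allylic from the outset.

Key step: step 1

## Route

**Step 1**
Reactants: 1 benzoic acid; 2 dioxygen
Product: 3 (1S,2R)-1,2-dihydroxycyclohexa-3,5-diene-1-carboxylic acid
Conditions: resting cells of Ralstonia eutropha B9 (mutant lacking the cis-diol dehydrogenase), 1 neutralized with NaOH and fed in portions, D-fructose, phosphate buffer pH 7.2, air, 30 °C; then cold acidification to pH 3, rapid EtOAc extraction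
Reagents that add atoms: dioxygen (2), O=O
Why: In the oxygenase component the benzoate carboxylate is anchored beside a mononuclear non-heme iron centre (divalent iron), which receives electrons from NADH through a reductase and a Rieske [2Fe–2S] cluster, binds O2 side-on and passes both oxygen atoms to the ipso and ortho carbons from one face of the ring. The closest known reaction type is arene cis-dihydroxylation by Rieske dioxygenases, and this ipso,ortho oxidation of benzoate by blocked mutants is established. No ring closes; C1–O and C2–O form and the ring is dearomatized to the 3,5-diene. C1 and C2 are both set by the enzyme: the cis relationship follows from suprafacial delivery of one O2 molecule, and the absolute sense (1S,2R) from the fixed orientation of the substrate in the active site. The step needs ipso,ortho regioselectivity, which the carboxylate-binding pocket provides, and it needs the diol not to be re-aromatized, which the missing dehydrogenase secures. The diol acid dehydrates easily to salicylic acid or phenol, so it should be extracted quickly from cold, briefly acidified medium.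

**Step 2**
Reactants: 3 (1S,2R)-1,2-dihydroxycyclohexa-3,5-diene-1-carboxylic acid
Product: 4 methyl (1S,2R)-1,2-dihydroxycyclohexa-3,5-diene-1-carboxylate
Conditions: TMSCHN2, MeOH/toluene, 0 °C
Reagents that add atoms: trimethylsilyldiazomethane, C[Si](C)(C)C=[N+]=[N-]
Why: Diazoalkane esterification of the carboxylic acid runs without acid catalysis, so the acid-labile dienediol is not dehydrated; the hydroxyls are not alkylated.

**Step 3**
Reactants: 4 methyl (1S,2R)-1,2-dihydroxycyclohexa-3,5-diene-1-carboxylate
Product: 5 methyl (1S,2R)-2-[(tert-butyldimethylsilyl)oxy]-1-hydroxycyclohexa-3,5-diene-1-carboxylate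
Conditions: TBSCl, imidazole, DMF, 0 °C to rt
Reagents that add atoms: tert-butyldimethylsilyl chloride, CC(C)(C)[Si](C)(C)Cl
Why: Silylation under these conditions takes the secondary C2 hydroxyl and leaves the tertiary, ester-flanked C1 hydroxyl free (steric differentiation); the C2 oxygen can then no longer direct an oxidant to C3=C4, and its silyl group screens the upper face of that alkene.

**Step 4**
Reactants: 5 methyl (1S,2R)-2-[(tert-butyldimethylsilyl)oxy]-1-hydroxycyclohexa-3,5-diene-1-carboxylate
Product: 6 methyl (1S,2R,5S,6S)-2-[(tert-butyldimethylsilyl)oxy]-5,6-epoxy-1-hydroxycyclohex-3-ene-1-carboxylate (epoxide on the upper face)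
Conditions: VO(acac)2 (cat.), TBHP (anhydrous, in decane), CH2Cl2, 0 °C to rt
Reagents that add atoms: tert-butyl hydroperoxide, CC(C)(C)OO
Why: Vanadium-catalysed hydroxyl-directed epoxidation: the C1 alkoxide binds the alkylperoxo complex of pentavalent vanadium and delivers oxygen to the allylic C5=C6 alkene on its own face, which sets C5 and C6 (epoxide cis to C1–OH); C3=C4 is only homoallylic to the free hydroxyl and is covered by the silyl ether.

**Step 5**
Reactants: 6 methyl (1S,2R,5S,6S)-2-[(tert-butyldimethylsilyl)oxy]-5,6-epoxy-1-hydroxycyclohex-3-ene-1-carboxylate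
Product: 7 methyl (1S,2R,5R,6S)-2-[(tert-butyldimethylsilyl)oxy]-1,5,6-trihydroxycyclohex-3-ene-1-carboxylate (C6–OH upper face, C5–OH lower face)
Conditions: HClO4 (cat.), THF/H2O 3:1, 0 °C
Reagents that add atoms: water, O
Why: Acid-catalysed hydrolysis of a vinyl epoxide: water attacks the allylic carbon C5 anti to the protonated epoxide oxygen, inverting C5 and leaving the C6–O bond intact, so C6–OH stays cis to C1–OH and C5–OH comes out trans to it. Attack at C6 is disfavoured next to the ester-bearing quaternary C1, and conjugate attack at C3 is hindered by the neighbouring silyl ether; participation of the ester carbonyl at C5 from the lower face would lead to the same C5 configuration.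

**Step 6**
Reactants: 7 methyl (1S,2R,5R,6S)-2-[(tert-butyldimethylsilyl)oxy]-1,5,6-trihydroxycyclohex-3-ene-1-carboxylate
Product: 9 methyl (1R,2R,5R,6S)-5,6-{[(2S,3S)-2,3-dimethoxybutane-2,3-diyl]bis(oxy)}-1,2-dihydroxycyclohex-3-ene-1-carboxylate, via tetraol ester 8 (not isolated)
Conditions: CSA (cat.), MeOH, rt; then butane-2,3-dione, HC(OMe)3, reflux
Reagents that add atoms: butane-2,3-dione, CC(=O)C(C)=O; methanol, CO
Why: Acidic methanol first cleaves the allylic silyl ether; butane-2,3-diacetal formation then selects the trans-diequatorial secondary C5/C6 diol (trans-fused 1,4-dioxane with both methoxy groups axial under anomeric control, which fixes both acetal carbons as S), while the cis pairs that involve the tertiary C1 hydroxyl are not bridged. The orthoformate removes the water formed.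

**Step 7**
Reactants: 9 methyl (1R,2R,5R,6S)-5,6-{[(2S,3S)-2,3-dimethoxybutane-2,3-diyl]bis(oxy)}-1,2-dihydroxycyclohex-3-ene-1-carboxylate
Product: 10 methyl (1S,5R,6S)-5,6-{[(2S,3S)-2,3-dimethoxybutane-2,3-diyl]bis(oxy)}-1-hydroxy-2-oxocyclohex-3-ene-1-carboxylate
Conditions: IBX (2-iodoxybenzoic acid), DMSO, rt
Reagents that add atoms: none
Why: IBX oxidizes the secondary allylic C2 alcohol to the enone without touching the tertiary C1 hydroxyl and without glycol cleavage; C2 becomes trigonal, which erases the configuration the enzyme set there.

**Step 8**
Reactants: 10 methyl (1S,5R,6S)-5,6-{[(2S,3S)-2,3-dimethoxybutane-2,3-diyl]bis(oxy)}-1-hydroxy-2-oxocyclohex-3-ene-1-carboxylate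
Product: 11 methyl (1R,2S,5R,6S)-5,6-{[(2S,3S)-2,3-dimethoxybutane-2,3-diyl]bis(oxy)}-1,2-dihydroxycyclohex-3-ene-1-carboxylate (C2–OH on the lower face, trans to C1–OH)
Conditions: Me4NBH(OAc)3, MeCN/AcOH 1:1, −20 °C to 0 °C
Reagents that add atoms: none
Why: Hydroxyl-directed reduction of the Evans–Saksena type: the C1 hydroxyl, axial in the acetal-locked ring, exchanges an acetate on boron, and the resulting alkoxyborohydride delivers hydride intramolecularly to the upper face of the C2 carbonyl, so the new C2 hydroxyl appears on the lower face. The reagent is too weak to reduce the enone without this assistance, which suppresses both the undirected axial attack that would restore the cis-diol and 1,4-reduction.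

**Step 9**
Reactants: 11 methyl (1R,2S,5R,6S)-5,6-{[(2S,3S)-2,3-dimethoxybutane-2,3-diyl]bis(oxy)}-1,2-dihydroxycyclohex-3-ene-1-carboxylate
Product: 12 (1R,2S,5R,6S)-5,6-{[(2S,3S)-2,3-dimethoxybutane-2,3-diyl]bis(oxy)}-1-(hydroxymethyl)cyclohex-3-ene-1,2-diol
Conditions: LiBH4, THF, 0 °C to rt
Reagents that add atoms: none
Why: Borohydride reduction of an α-hydroxy ester, activated by chelation to the neighbouring alkoxide, should give the primary alcohol at C7; the acetal, the alkene and the stereocentres are not affected.

**Step 10**
Reactants: 12 (1R,2S,5R,6S)-5,6-{[(2S,3S)-2,3-dimethoxybutane-2,3-diyl]bis(oxy)}-1-(hydroxymethyl)cyclohex-3-ene-1,2-diol; 13 benzoyl chloride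
Product: 14 [(1R,2S,5R,6S)-2-(benzoyloxy)-5,6-{[(2S,3S)-2,3-dimethoxybutane-2,3-diyl]bis(oxy)}-1-hydroxycyclohex-3-en-1-yl]methyl benzoate
Conditions: BzCl (2.5 equiv), pyridine, DMAP (cat.), CH2Cl2, 0 °C to rt
Reagents that add atoms: benzoyl chloride (13), O=C(Cl)c1ccccc1
Why: DMAP-catalysed acylation takes the primary C7 and the secondary allylic C2 hydroxyl; the tertiary C1 hydroxyl is too hindered to react at this temperature and the C5/C6 oxygens are masked.

**Step 11**
Reactants: 14 [(1R,2S,5R,6S)-2-(benzoyloxy)-5,6-{[(2S,3S)-2,3-dimethoxybutane-2,3-diyl]bis(oxy)}-1-hydroxycyclohex-3-en-1-yl]methyl benzoate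
Product: 15 [(1S,2S,5R,6S)-2-(benzoyloxy)-1,5,6-trihydroxycyclohex-3-en-1-yl]methyl benzoate
Conditions: TFA/H2O 9:1, 0 °C to rt, short reaction time
Reagents that add atoms: none
Why: Aqueous acid hydrolyses the bis-ketal to the C5/C6 diol with release of the diketone; under acid the benzoates should neither hydrolyse nor migrate as they would under base, and no stereocentre is touched.

## Compound list

1 | benzoic acid | OC(=O)c1ccccc1 | starting material
2 | dioxygen | O=O | starting material
3 | (1S,2R)-1,2-dihydroxycyclohexa-3,5-diene-1-carboxylic acid | OC(=O)[C@@]1(O)[C@H](O)C=CC=C1 | intermediate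
4 | methyl (1S,2R)-1,2-dihydroxycyclohexa-3,5-diene-1-carboxylate | COC(=O)[C@@]1(O)[C@H](O)C=CC=C1 | intermediate
5 | methyl (1S,2R)-2-[(tert-butyldimethylsilyl)oxy]-1-hydroxycyclohexa-3,5-diene-1-carboxylate | COC(=O)[C@@]1(O)[C@H](O[Si](C)(C)C(C)(C)C)C=CC=C1 | intermediate
6 | methyl (1S,2R,5S,6S)-2-[(tert-butyldimethylsilyl)oxy]-5,6-epoxy-1-hydroxycyclohex-3-ene-1-carboxylate | COC(=O)[C@@]1(O)[C@H](O[Si](C)(C)C(C)(C)C)C=C[C@@H]2O[C@H]12 | intermediate
7 | methyl (1S,2R,5R,6S)-2-[(tert-butyldimethylsilyl)oxy]-1,5,6-trihydroxycyclohex-3-ene-1-carboxylate | COC(=O)[C@@]1(O)[C@H](O[Si](C)(C)C(C)(C)C)C=C[C@@H](O)[C@@H]1O | intermediate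
8 | methyl (1R,2R,5R,6S)-1,2,5,6-tetrahydroxycyclohex-3-ene-1-carboxylate | COC(=O)[C@@]1(O)[C@H](O)C=C[C@@H](O)[C@@H]1O | intermediate (not isolated)
9 | methyl (1R,2R,5R,6S)-5,6-{[(2S,3S)-2,3-dimethoxybutane-2,3-diyl]bis(oxy)}-1,2-dihydroxycyclohex-3-ene-1-carboxylate | COC(=O)[C@@]1(O)[C@H](O)C=C[C@H]2O[C@](C)(OC)[C@@](C)(OC)O[C@H]12 | intermediate
10 | methyl (1S,5R,6S)-5,6-{[(2S,3S)-2,3-dimethoxybutane-2,3-diyl]bis(oxy)}-1-hydroxy-2-oxocyclohex-3-ene-1-carboxylate | COC(=O)[C@@]1(O)C(=O)C=C[C@H]2O[C@](C)(OC)[C@@](C)(OC)O[C@H]12 | intermediate
11 | methyl (1R,2S,5R,6S)-5,6-{[(2S,3S)-2,3-dimethoxybutane-2,3-diyl]bis(oxy)}-1,2-dihydroxycyclohex-3-ene-1-carboxylate | COC(=O)[C@@]1(O)[C@@H](O)C=C[C@H]2O[C@](C)(OC)[C@@](C)(OC)O[C@H]12 | intermediate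
12 | (1R,2S,5R,6S)-5,6-{[(2S,3S)-2,3-dimethoxybutane-2,3-diyl]bis(oxy)}-1-(hydroxymethyl)cyclohex-3-ene-1,2-diol | OC[C@@]1(O)[C@@H](O)C=C[C@H]2O[C@](C)(OC)[C@@](C)(OC)O[C@H]12 | intermediate
13 | benzoyl chloride | O=C(Cl)c1ccccc1 | starting material
14 | [(1R,2S,5R,6S)-2-(benzoyloxy)-5,6-{[(2S,3S)-2,3-dimethoxybutane-2,3-diyl]bis(oxy)}-1-hydroxycyclohex-3-en-1-yl]methyl benzoate | O=C(OC[C@@]1(O)[C@@H](OC(=O)c3ccccc3)C=C[C@H]2O[C@](C)(OC)[C@@](C)(OC)O[C@H]12)c1ccccc1 | intermediate
15 | [(1S,2S,5R,6S)-2-(benzoyloxy)-1,5,6-trihydroxycyclohex-3-en-1-yl]methyl benzoate | O=C(OC[C@@]1(O)[C@@H](OC(=O)c2ccccc2)C=C[C@@H](O)[C@@H]1O)c1ccccc1 | target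

## Step count and least certain steps

Total step count: 11. Longest linear sequence: 11 steps (1 to 15); benzoyl chloride 13 enters at step 10.

**Step 1 (key step).** The diol may be re-aromatized if revertant cells regain dehydrogenase activity, the cells may be inhibited by accumulating product, and the diol acid may dehydrate during acidic isolation. The fallback replaces the blocked mutant by a recombinant host: Escherichia coli expressing the cloned three-component benzoate 1,2-dioxygenase has no pathway that consumes the diol. Benzoate 1 is fed with glucose under air, and the medium is worked up as in step 1. The fallback sets out from 1 and 2 and comes back to the route at 3.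

**Step 4.** Oxygen transfer may go to the wrong alkene or face if the tertiary, ester-chelated C1 hydroxyl binds vanadium poorly, and the Lewis-acidic metal may trigger ionization and aromatization of the diene. The fallback gives up the epoxide and uses syn-dihydroxylation followed by inversion of the allylic carbinol. From 5, hydrogen-bond-directed dihydroxylation with stoichiometric OsO4·TMEDA (CH2Cl2, −78 °C, osmate ester released with ethylenediamine) should add both oxygens to C5=C6 on the upper face and give the all-cis triol F1. MnO2 should then oxidize only its allylic C5 hydroxyl to the α-hydroxy enone F2. Me4NBH(OAc)3, directed by the upper-face C6 and C1 hydroxyls, should deliver hydride to the upper face of C5 and place the C5 hydroxyl on the lower face. The fallback comes back to the route at 7 and bypasses 6.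

**Step 5.** Water may attack in the conjugate sense at C3, the silyl ether may be lost early, or the ester may participate, any of which erodes regiocontrol. The fallback makes the C5–O bond intramolecularly. From 6, LiOH in THF/H2O should give the epoxy acid F3. On treatment with CSA in CH2Cl2 its carboxyl group, held on the lower face, can reach only C5 and should open the epoxide anti to give the bridged lactone F4, with C5–O on the lower face. NaOMe in MeOH should open the strained lactone to the methyl ester. The fallback comes back to the route at 7.

**Step 8.** Ligand exchange at the hindered tertiary C1 hydroxyl may be too slow, so that the ketone does not react, or undirected hydride attack from the lower face may return the cis-diol. The fallback avoids the ketone and inverts C2 by substitution. From 9, a Mitsunobu reaction (4-nitrobenzoic acid, PPh3, DIAD, THF) should displace the activated secondary allylic C2 oxygen with inversion and give the inverted 4-nitrobenzoate F5; the tertiary hydroxyl does not take part. K2CO3 in MeOH should then cleave the aryl ester. The fallback comes back to the route at 11 and bypasses 10.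

## Further compounds

F0 | step 1 | none | none
F1 | step 4 | methyl (1S,2R,5S,6S)-2-[(tert-butyldimethylsilyl)oxy]-1,5,6-trihydroxycyclohex-3-ene-1-carboxylate (C1, C5 and C6 hydroxyls all on the upper face) | COC(=O)[C@@]1(O)[C@H](O[Si](C)(C)C(C)(C)C)C=C[C@H](O)[C@@H]1O
F2 | step 4 | methyl (1S,2R,6R)-2-[(tert-butyldimethylsilyl)oxy]-1,6-dihydroxy-5-oxocyclohex-3-ene-1-carboxylate | COC(=O)[C@@]1(O)[C@H](O[Si](C)(C)C(C)(C)C)C=CC(=O)[C@@H]1O
F3 | step 5 | (1S,2R,5S,6S)-2-[(tert-butyldimethylsilyl)oxy]-5,6-epoxy-1-hydroxycyclohex-3-ene-1-carboxylic acid | OC(=O)[C@@]1(O)[C@H](O[Si](C)(C)C(C)(C)C)C=C[C@@H]2O[C@H]12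
F4 | step 5 | 2-[(tert-butyldimethylsilyl)oxy]-1,8-dihydroxy-6-oxabicyclo[3.2.1]oct-3-en-7-one (lactone from C7 to the lower-face oxygen at C5; hydroxyls at C1 and C6 of the ring numbering on the upper face) | O=C1[C@@]2(O)[C@H](O[Si](C)(C)C(C)(C)C)C=C[C@@H](O1)[C@@H]2O
F5 | step 8 | methyl (1R,2S,5R,6S)-5,6-{[(2S,3S)-2,3-dimethoxybutane-2,3-diyl]bis(oxy)}-1-hydroxy-2-[(4-nitrobenzoyl)oxy]cyclohex-3-ene-1-carboxylate | COC(=O)[C@@]1(O)[C@@H](OC(=O)c3ccc(cc3)[N+](=O)[O-])C=C[C@H]2O[C@](C)(OC)[C@@](C)(OC)O[C@H]12
A1 | alternative 1 | (1E,3E)-buta-1,3-diene-1,4-diyl diacetate | CC(=O)O/C=C/C=C/OC(C)=O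
A2 | alternative 1 | methyl 2-oxo-1,3-dioxole-4-carboxylate | COC(=O)C1=COC(=O)O1
A3 | alternative 1 | methyl 2,5-diacetoxy-1,6-(carbonyldioxy)cyclohex-3-ene-1-carboxylate (carbonate trans to both acetates) | COC(=O)[C@@]1(OC(=O)O2)[C@@H](OC(C)=O)C=C[C@@H](OC(C)=O)[C@@H]12
A4 | alternative 2 | 3-hydroxy-2H-pyran-2-one | O=C1OC=CC=C1O
A5 | alternative 2 | (E)-hex-3-ene-2,5-dione | CC(=O)/C=C/C(C)=O
A6 | alternative 2 | trans-7,8-diacetyl-4-hydroxy-2-oxabicyclo[2.2.2]oct-5-en-3-one (8-acetyl syn to the alkene) | O=C1[C@@]2(O)C=C[C@@H](O1)[C@@H](C(C)=O)[C@@H]2C(C)=O
A7 | alternative 3 | 4-hydroxybenzyl benzoate | O=C(OCc1ccc(O)cc1)c1ccccc1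
A8 | alternative 3 | (1-hydroxy-4-oxocyclohexa-2,5-dien-1-yl)methyl benzoate | O=C(OCC1(O)C=CC(=O)C=C1)c1ccccc1
A9 | alternative 3 | (syn-5,6-epoxy-1-hydroxy-4-oxocyclohex-2-en-1-yl)methyl benzoate | O=C(OC[C@@]1(O)C=CC(=O)[C@@H]2O[C@H]12)c1ccccc1
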